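**Strategy.** The 14-membered ring is closed last, between the allylic CH2 (C4) and the CH2 next to the carbinol-bearing methine (C5); ring numbering: C1 carries the acetate, C2=C3 and C8=C9 are the olefins, C12–C13 the epoxide. The key step exploits the 1,4-relationship of the C1 oxygen and C4 across the E-C2=C3 bond: zerovalent palladium ionises a C1–C2 vinyl epoxide carrying a C3 isopropenyl group, and a C5 bis(phenylsulfonyl) carbanion attacks the distal terminus C4. One operation forms the ring, the E-trisubstituted olefin and the free C1 carbinol. The acyclic bis-epoxide precursor comes from two fragments joined by Negishi coupling at C9–C10.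

Key step: step 13

Remark: the antipodes of the bishydroxamic acid ligand (step 5) and of the diphenylpyrrolidine catalyst (step 8) are to be chosen by their published facial models so that the configurations written below result; C15 is the carbinol carbon of the hydroxypropyl group.

Step 1
Reactants: 1 bis(phenylsulfonyl)methane; 2 ethyl (2E)-4-oxobut-2-enoate
Product: 3 ethyl (2R)-2-[bis(phenylsulfonyl)methyl]-4-oxobutanoate
Conditions: (R)-α,α-diphenylprolinol trimethylsilyl ether (10 mol %), toluene, rt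
Reagents that add atoms: none
Why: Iminium-catalysed Michael addition of the C–H acid to the enal β-carbon (Jørgensen–Hayashi catalysis); the (R)-catalyst shields one face of the E-iminium, so C6 should form with the (R) configuration the target needs.

Step 2
Reactants: 3 ethyl (2R)-2-[bis(phenylsulfonyl)methyl]-4-oxobutanoate
Product: 4 ethyl (2R,4Z)-2-[bis(phenylsulfonyl)methyl]-5-iodohex-4-enoate
Conditions: EtPPh3I, n-BuLi, THF, −78 °C; I2; NaHMDS (excess); then 3, −78 → −20 °C
Reagents that add atoms: ethyltriphenylphosphonium iodide CC[P+](c1ccccc1)(c1ccccc1)c1ccccc1.[I-]; iodine II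
Why: Stork–Zhao Wittig olefination with the α-iodo ylide should give the (Z)-2-iodoalkene (iodine cis to C7) under kinetic control; the bis-sulfone is carried as its sodium salt, which also protects C6 from enolisation.

Step 3
Reactants: 4 ethyl (2R,4Z)-2-[bis(phenylsulfonyl)methyl]-5-iodohex-4-enoate
Product: 6 (3R,5Z)-3-[bis(phenylsulfonyl)methyl]-6-iodo-2-methylhept-5-en-2-ol, via methyl ketone 5 (not isolated)
Conditions: MeMgBr (excess), THF, −20 → 0 °C
Reagents that add atoms: methylmagnesium bromide C[Mg]Br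
Why: Double Grignard addition to the ester gives the tertiary carbinol; the acidic bis-sulfone C–H is deprotonated first, and the vinyl iodide and the C6 centre should be untouched.

Step 4
Reactants: 7 but-3-en-1-ylmagnesium bromide; 8 propyne; 9 oxirane
Product: 11 (3Z)-4-methylocta-3,7-dien-1-ol, via alkenylcopper 10 (not isolated)
Conditions: CuBr·SMe2, Et2O/Me2S, −45 °C; propyne, −25 °C; then oxirane, HMPA, −25 → 0 °C; aq. NH4Cl
Reagents that add atoms: none
Why: Normant carbocupration adds the alkylcopper syn across propyne (copper cis to the butenyl chain), and alkylation of the alkenylcopper by oxirane occurs with retention, fixing the Z-trisubstituted olefin with C11 and C14 cis.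

Step 5
Reactants: 11 (3Z)-4-methylocta-3,7-dien-1-ol
Product: 12 2-[(2S,3R)-3-(but-3-en-1-yl)-3-methyloxiran-2-yl]ethan-1-ol
Conditions: VO(OiPr)3 (2 mol %), C2-symmetric bishydroxamic acid ligand (4 mol %, antipode giving the (2S,3R) oxirane), cumene hydroperoxide, toluene, 0 °C → rt
Reagents that add atoms: cumene hydroperoxide CC(C)(OO)c1ccccc1
Why: Vanadium-catalysed asymmetric epoxidation directed by the homoallylic hydroxyl (Yamamoto type) should oxidise only the proximal trisubstituted olefin, stereospecifically (cis epoxide) and with face selection by the ligand; the terminal vinyl group is not directed and remains.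

Step 6
Reactants: 12 2-[(2S,3R)-3-(but-3-en-1-yl)-3-methyloxiran-2-yl]ethan-1-ol
Product: 13 (2R,3S)-2-(but-3-en-1-yl)-3-(2-iodoethyl)-2-methyloxirane
Conditions: I2, PPh3, imidazole, CH2Cl2, 0 °C
Reagents that add atoms: iodine II
Why: Appel-type iodination (Garegg–Samuelsson) of the primary alcohol by SN2 on the alkoxyphosphonium ion; the trisubstituted epoxide should survive the buffered, cold conditions.

Step 7
Reactants: 13 (2R,3S)-2-(but-3-en-1-yl)-3-(2-iodoethyl)-2-methyloxirane
Product: 14 3-[(2R,3S)-3-(2-iodoethyl)-2-methyloxiran-2-yl]propanal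
Conditions: K2OsO4·2H2O (2 mol %), NaIO4, 2,6-lutidine, dioxane/H2O, rt
Reagents that add atoms: sodium periodate [Na+].[O-]I(=O)(=O)=O
Why: Lemieux–Johnson oxidative cleavage of the only olefin gives the C2 aldehyde with loss of one carbon; lutidine buffering protects the epoxide, and the alkyl iodide is spared, which is why ozone is avoided.

Step 8
Reactants: 14 3-[(2R,3S)-3-(2-iodoethyl)-2-methyloxiran-2-yl]propanal
Product: 15 (2R)-2-chloro-3-[(2R,3S)-3-(2-iodoethyl)-2-methyloxiran-2-yl]propanal
Conditions: N-chlorosuccinimide, trans-2,5-diphenylpyrrolidine (10 mol %, antipode giving the (2R)-chloride), CH2Cl2, 0 °C; used at once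
Reagents that add atoms: N-chlorosuccinimide O=C1CCC(=O)N1Cl
Why: Enamine-catalysed α-chlorination (Jørgensen type) sets the C1 chloride by catalyst control; the (R)-chloride is needed because step 12 inverts this centre.

Step 9
Reactants: 15 (2R)-2-chloro-3-[(2R,3S)-3-(2-iodoethyl)-2-methyloxiran-2-yl]propanal
Product: 16 (3S,4R)-4-chloro-5-[(2R,3S)-3-(2-iodoethyl)-2-methyloxiran-2-yl]-2-methylpent-1-en-3-ol
Conditions: isopropenylmagnesium bromide, THF, −78 °C
Reagents that add atoms: isopropenylmagnesium bromide CC(=C)[Mg]Br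
Why: Grignard addition to the α-chloro aldehyde (Cornforth-type, anti-chlorohydrin expected as the major isomer, drawn); the configuration of the new C2 carbinol is of no consequence because C2 becomes sp2 in step 13.

Step 10
Reactants: 16 (3S,4R)-4-chloro-5-[(2R,3S)-3-(2-iodoethyl)-2-methyloxiran-2-yl]-2-methylpent-1-en-3-ol
Product: 17 {[(3S,4R)-4-chloro-5-[(2R,3S)-3-(2-iodoethyl)-2-methyloxiran-2-yl]-2-methylpent-1-en-3-yl]oxy}(triethyl)silane
Conditions: TESOTf, 2,6-lutidine, CH2Cl2, −78 °C
Reagents that add atoms: triethylsilyl trifluoromethanesulfonate CC[Si](CC)(CC)OS(=O)(=O)C(F)(F)F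
Why: Silylation masks the chlorohydrin, so that no vinyl epoxide is present during the palladium-catalysed coupling and no free hydroxyl quenches the organozinc; the non-nucleophilic base avoids alkylation by the primary iodide.

Step 11
Reactants: 17 {[(3S,4R)-4-chloro-5-[(2R,3S)-3-(2-iodoethyl)-2-methyloxiran-2-yl]-2-methylpent-1-en-3-yl]oxy}(triethyl)silane; 6 (3R,5Z)-3-[bis(phenylsulfonyl)methyl]-6-iodo-2-methylhept-5-en-2-ol
Product: 19 (3R,5Z)-3-[bis(phenylsulfonyl)methyl]-8-[(2S,3R)-3-{(2R,3S)-2-chloro-4-methyl-3-[(triethylsilyl)oxy]pent-4-en-1-yl}-3-methyloxiran-2-yl]-2,6-dimethyloct-5-en-2-ol, via alkylzinc iodide 18 (not isolated)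
Conditions: 17, Zn dust, LiCl, THF, 35 °C; then 6, Pd(OAc)2 (3 mol %), SPhos (6 mol %), THF, rt
Reagents that add atoms: none
Why: Negishi sp3–sp2 coupling: zinc inserts into the primary iodide only, and coupling with the Z-vinyl iodide should proceed with retention of olefin geometry; no base is present, so the bis-sulfone C–H stays protonated and the silylated chlorohydrin is inert.

Step 12
Reactants: 19 (3R,5Z)-3-[bis(phenylsulfonyl)methyl]-8-[(2S,3R)-3-{(2R,3S)-2-chloro-4-methyl-3-[(triethylsilyl)oxy]pent-4-en-1-yl}-3-methyloxiran-2-yl]-2,6-dimethyloct-5-en-2-ol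
Product: 21 (3R,5Z)-3-[bis(phenylsulfonyl)methyl]-2,6-dimethyl-8-[(2S,3R)-3-methyl-3-{[(2S,3S)-3-(prop-1-en-2-yl)oxiran-2-yl]methyl}oxiran-2-yl]oct-5-en-2-ol, via chlorohydrin 20 (not isolated)
Conditions: TBAF, THF, 0 °C → rt
Reagents that add atoms: none
Why: Fluoride desilylation liberates the C2 alkoxide, which displaces the neighbouring chloride (Williamson-type epoxide closure) with inversion at C1, giving the (1S)-configured trans vinyl epoxide.

Step 13
Reactants: 21 (3R,5Z)-3-[bis(phenylsulfonyl)methyl]-2,6-dimethyl-8-[(2S,3R)-3-methyl-3-{[(2S,3S)-3-(prop-1-en-2-yl)oxiran-2-yl]methyl}oxiran-2-yl]oct-5-en-2-ol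
Product: 22 (1S,2E,6R,8Z,12S,13R)-12,13-epoxy-6-(2-hydroxypropan-2-yl)-3,9,13-trimethyl-5,5-bis(phenylsulfonyl)cyclotetradeca-2,8-dien-1-ol
Conditions: Pd(PPh3)4 (10 mol %), dppe (10 mol %), THF, reflux, slow addition (high dilution)
Reagents that add atoms: none
Why: Zerovalent palladium ionises the allylic C2–O bond of the vinyl epoxide with inversion to a zwitterionic π-allyl (C2–C3–C4) palladium alkoxide; the C1 alkoxide removes the C5–H of the bis-sulfone (pKa about 12), and the soft carbanion attacks the unsubstituted terminus C4 anti to the metal, closing the ring and releasing the catalyst. The closest known reaction type is the Tsuji–Trost alkylation of vinyl epoxides under neutral conditions in its macrocyclisation form (sulfone-stabilised carbanion onto a vinyl epoxide). The 14-membered carbocycle closes in a formally endo SN2′ mode, C2 and C3 of the allyl unit becoming ring atoms; attack at C2 (12-membered ring with an exocyclic isopropenyl group) is disfavoured because C2 is secondary and sits next to the alkoxide. No stereocentre is created: C5 carries two identical sulfonyl groups, C1 keeps its (S) configuration because its C–O bond is never broken, and C2 loses its stereochemistry, so the chlorohydrin epimers of step 9 converge. The step needs E geometry at C2=C3, expected from the syn π-allyl complex (C1 substituent anti to C4), and ring closure over oligomerisation, secured by slow addition and by generation of the nucleophile only after ionisation in the same molecule. The non-allylic C12–C13 epoxide is not ionised, and the hindered tertiary hydroxyl should not compete as a nucleophile.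

Step 14
Reactants: 22 (1S,2E,6R,8Z,12S,13R)-12,13-epoxy-6-(2-hydroxypropan-2-yl)-3,9,13-trimethyl-5,5-bis(phenylsulfonyl)cyclotetradeca-2,8-dien-1-ol
Product: 23 (1S,2E,6R,8Z,12S,13R)-12,13-epoxy-6-(2-hydroxypropan-2-yl)-3,9,13-trimethylcyclotetradeca-2,8-dien-1-ol
Conditions: Na(Hg) (6 %), Na2HPO4, MeOH/THF, −20 → 0 °C
Reagents that add atoms: none
Why: Reductive desulfonylation by electron transfer from sodium amalgam cleaves both C–S bonds and turns C5 into CH2; the buffered conditions should leave the epoxide, the olefins and the free alcohols intact.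

Step 15
Reactants: 23 (1S,2E,6R,8Z,12S,13R)-12,13-epoxy-6-(2-hydroxypropan-2-yl)-3,9,13-trimethylcyclotetradeca-2,8-dien-1-ol
Product: 24 (1S,2E,6R,8Z,12S,13R)-12,13-epoxy-6-(2-hydroxypropan-2-yl)-3,9,13-trimethylcyclotetradeca-2,8-dien-1-yl acetate
Conditions: Ac2O (1.5 equiv), pyridine, DMAP (cat.), CH2Cl2, 0 °C
Reagents that add atoms: acetic anhydride CC(=O)OC(C)=O
Why: Acylation of the secondary allylic alcohol with retention at C1; the hindered tertiary alcohol should not be acetylated at 0 °C with limited anhydride.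

**Compound list**
1 | bis(phenylsulfonyl)methane | O=S(=O)(c1ccccc1)CS(=O)(=O)c1ccccc1 | starting material
2 | ethyl (2E)-4-oxobut-2-enoate | CCOC(=O)/C=C/C=O | starting material
3 | ethyl (2R)-2-[bis(phenylsulfonyl)methyl]-4-oxobutanoate | O=S(=O)(c1ccccc1)C(S(=O)(=O)c1ccccc1)[C@@H](C(=O)OCC)CC=O | intermediate
4 | ethyl (2R,4Z)-2-[bis(phenylsulfonyl)methyl]-5-iodohex-4-enoate | O=S(=O)(c1ccccc1)C(S(=O)(=O)c1ccccc1)[C@@H](C(=O)OCC)C/C=C(/C)I | intermediate
5 | (3R,5Z)-3-[bis(phenylsulfonyl)methyl]-6-iodohept-5-en-2-one (methyl ketone, not isolated) | O=S(=O)(c1ccccc1)C(S(=O)(=O)c1ccccc1)[C@@H](C(C)=O)C/C=C(/C)I | intermediate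
6 | (3R,5Z)-3-[bis(phenylsulfonyl)methyl]-6-iodo-2-methylhept-5-en-2-ol | O=S(=O)(c1ccccc1)C(S(=O)(=O)c1ccccc1)[C@@H](C(C)(C)O)C/C=C(/C)I | intermediate
7 | but-3-en-1-ylmagnesium bromide | C=CCC[Mg]Br | starting material
8 | propyne | CC#C | starting material
9 | oxirane | C1CO1 | starting material
10 | [(1Z)-2-methylhexa-1,5-dien-1-yl]copper (alkenylcopper, not isolated) | [Cu]/C=C(/C)CCC=C | intermediate
11 | (3Z)-4-methylocta-3,7-dien-1-ol | OCC/C=C(/C)CCC=C | intermediate
12 | 2-[(2S,3R)-3-(but-3-en-1-yl)-3-methyloxiran-2-yl]ethan-1-ol | OCC[C@@H]1O[C@]1(C)CCC=C | intermediate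
13 | (2R,3S)-2-(but-3-en-1-yl)-3-(2-iodoethyl)-2-methyloxirane | ICC[C@@H]1O[C@]1(C)CCC=C | intermediate
14 | 3-[(2R,3S)-3-(2-iodoethyl)-2-methyloxiran-2-yl]propanal | ICC[C@@H]1O[C@]1(C)CCC=O | intermediate
15 | (2R)-2-chloro-3-[(2R,3S)-3-(2-iodoethyl)-2-methyloxiran-2-yl]propanal | ICC[C@@H]1O[C@]1(C)C[C@@H](Cl)C=O | intermediate
16 | (3S,4R)-4-chloro-5-[(2R,3S)-3-(2-iodoethyl)-2-methyloxiran-2-yl]-2-methylpent-1-en-3-ol | ICC[C@@H]1O[C@]1(C)C[C@@H](Cl)[C@@H](O)C(C)=C | intermediate
17 | {[(3S,4R)-4-chloro-5-[(2R,3S)-3-(2-iodoethyl)-2-methyloxiran-2-yl]-2-methylpent-1-en-3-yl]oxy}(triethyl)silane | ICC[C@@H]1O[C@]1(C)C[C@@H](Cl)[C@@H](O[Si](CC)(CC)CC)C(C)=C | intermediate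
18 | alkylzinc iodide derived from 17 (not isolated) | I[Zn]CC[C@@H]1O[C@]1(C)C[C@@H](Cl)[C@@H](O[Si](CC)(CC)CC)C(C)=C | intermediate
19 | (3R,5Z)-3-[bis(phenylsulfonyl)methyl]-8-[(2S,3R)-3-{(2R,3S)-2-chloro-4-methyl-3-[(triethylsilyl)oxy]pent-4-en-1-yl}-3-methyloxiran-2-yl]-2,6-dimethyloct-5-en-2-ol | O=S(=O)(c1ccccc1)C(S(=O)(=O)c1ccccc1)[C@@H](C(C)(C)O)C/C=C(/C)CC[C@@H]1O[C@]1(C)C[C@@H](Cl)[C@@H](O[Si](CC)(CC)CC)C(C)=C | intermediate
20 | (3R,5Z)-3-[bis(phenylsulfonyl)methyl]-8-{(2S,3R)-3-[(2R,3S)-2-chloro-3-hydroxy-4-methylpent-4-en-1-yl]-3-methyloxiran-2-yl}-2,6-dimethyloct-5-en-2-ol (chlorohydrin, not isolated) | O=S(=O)(c1ccccc1)C(S(=O)(=O)c1ccccc1)[C@@H](C(C)(C)O)C/C=C(/C)CC[C@@H]1O[C@]1(C)C[C@@H](Cl)[C@@H](O)C(C)=C | intermediate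
21 | (3R,5Z)-3-[bis(phenylsulfonyl)methyl]-2,6-dimethyl-8-[(2S,3R)-3-methyl-3-{[(2S,3S)-3-(prop-1-en-2-yl)oxiran-2-yl]methyl}oxiran-2-yl]oct-5-en-2-ol | O=S(=O)(c1ccccc1)C(S(=O)(=O)c1ccccc1)[C@@H](C(C)(C)O)C/C=C(/C)CC[C@@H]1O[C@]1(C)C[C@@H]1O[C@H]1C(C)=C | intermediate
22 | (1S,2E,6R,8Z,12S,13R)-12,13-epoxy-6-(2-hydroxypropan-2-yl)-3,9,13-trimethyl-5,5-bis(phenylsulfonyl)cyclotetradeca-2,8-dien-1-ol | O[C@@H]1/C=C(\C)CC(S(=O)(=O)c3ccccc3)(S(=O)(=O)c3ccccc3)[C@@H](C(C)(C)O)C/C=C(/C)CC[C@@H]2O[C@]2(C)C1 | intermediate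
23 | (1S,2E,6R,8Z,12S,13R)-12,13-epoxy-6-(2-hydroxypropan-2-yl)-3,9,13-trimethylcyclotetradeca-2,8-dien-1-ol | O[C@@H]1/C=C(\C)CC[C@@H](C(C)(C)O)C/C=C(/C)CC[C@@H]2O[C@]2(C)C1 | intermediate
24 | (1S,2E,6R,8Z,12S,13R)-12,13-epoxy-6-(2-hydroxypropan-2-yl)-3,9,13-trimethylcyclotetradeca-2,8-dien-1-yl acetate (CNP0254503.1) | CC(=O)O[C@@H]1/C=C(\C)CC[C@@H](C(C)(C)O)C/C=C(/C)CC[C@@H]2O[C@]2(C)C1 | target

Total step count: 15. Longest linear sequence: 12 steps (steps 4–15; steps 1–3 make the other coupling partner).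

**Steps most likely to fail**

1. Step 13 (key macrocyclisation). What may go wrong: C–C bond formation at the congested tertiary bis-sulfonyl carbanion may be slow, so that oligomerisation and syn–anti isomerisation of the π-allyl intermediate (loss of E geometry) take over. Fallback, setting out from 21 and returning at 23: the vinyl epoxide of 21 is opened with Pd(PPh3)4 and excess AcOH in THF, where acetate attacks C4 while the bis-sulfone stays protonated, to give the (E)-1,4-hydroxy acetate F1. SmI2 in THF–MeOH at −78 °C removes one sulfonyl group and K2CO3/MeOH cleaves the acetate, giving the mono-sulfone diol F2. N-chlorosuccinimide/Me2S converts the primary allylic alcohol selectively into the allylic chloride F3. LDA (3.3 equiv, THF, −78 °C, high dilution) then closes the same C4–C5 bond by SN2 alkylation of the less hindered α-sulfonyl carbanion, with the olefin geometry already fixed, to the macrocyclic mono-sulfone F4. Na(Hg)/Na2HPO4/MeOH removes the sulfone and gives 23.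

2. Step 11 (fragment coupling). What may go wrong: protonolysis of the alkylzinc by the acidic C–H and O–H of 6, and Lewis-acid opening of the epoxide during zinc insertion. Fallback, setting out from 17 and 6 and returning at 19: direct reductive cross-electrophile coupling of the two iodides (NiI2, 4,4′-di-tert-butyl-2,2′-bipyridine, Mn powder, NaI, DMA, rt), which needs no preformed organometallic reagent and tolerates acidic protons; this fallback makes no new compound (F0).

3. Step 2 (iodo-olefination). What may go wrong: the basic iodo-ylide may enolise or merely deprotonate the substrate, giving low conversion or eroded Z selectivity. Fallback, setting out from 3 and returning at 19: dibromo-olefination of 3 (CBr4, PPh3, CH2Cl2, 0 °C) gives the 1,1-dibromoalkene ethyl (2R)-2-[bis(phenylsulfonyl)methyl]-5,5-dibromopent-4-enoate F5. Trans-selective palladium-catalysed mono-methylation (MeZnCl, Pd(PPh3)4, THF) replaces the bromine trans to the chain and leaves ethyl (2R,4Z)-2-[bis(phenylsulfonyl)methyl]-5-bromohex-4-enoate F6. MeMgBr gives (3R,5Z)-3-[bis(phenylsulfonyl)methyl]-6-bromo-2-methylhept-5-en-2-ol F7, which takes the place of 6 in the Negishi coupling of step 11 to give 19.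

**Further compounds**
F1 | step 13 | (E)-1,4-hydroxy acetate: seco bis-sulfone with C1–OH (S), E-C2=C3 and C4–OAc | O=S(=O)(c1ccccc1)C(S(=O)(=O)c1ccccc1)[C@@H](C(C)(C)O)C/C=C(/C)CC[C@@H]1O[C@]1(C)C[C@H](O)/C=C(\C)COC(C)=O
F2 | step 13 | mono-sulfone diol (C5H2SO2Ph, C1–OH, C4–OH) | O=S(=O)(c1ccccc1)C[C@@H](C(C)(C)O)C/C=C(/C)CC[C@@H]1O[C@]1(C)C[C@H](O)/C=C(\C)CO
F3 | step 13 | mono-sulfone (E)-allylic chloride | O=S(=O)(c1ccccc1)C[C@@H](C(C)(C)O)C/C=C(/C)CC[C@@H]1O[C@]1(C)C[C@H](O)/C=C(\C)CCl
F4 | step 13 | macrocyclic C5 mono-sulfone diol (C5 epimers) | O[C@@H]1/C=C(\C)CC(S(=O)(=O)c3ccccc3)[C@@H](C(C)(C)O)C/C=C(/C)CC[C@@H]2O[C@]2(C)C1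
F0 | step 11 | none | none
F5 | step 2 | ethyl (2R)-2-[bis(phenylsulfonyl)methyl]-5,5-dibromopent-4-enoate | O=S(=O)(c1ccccc1)C(S(=O)(=O)c1ccccc1)[C@@H](C(=O)OCC)CC=C(Br)Br
F6 | step 2 | ethyl (2R,4Z)-2-[bis(phenylsulfonyl)methyl]-5-bromohex-4-enoate | O=S(=O)(c1ccccc1)C(S(=O)(=O)c1ccccc1)[C@@H](C(=O)OCC)C/C=C(/C)Br
F7 | step 2 | (3R,5Z)-3-[bis(phenylsulfonyl)methyl]-6-bromo-2-methylhept-5-en-2-ol | O=S(=O)(c1ccccc1)C(S(=O)(=O)c1ccccc1)[C@@H](C(C)(C)O)C/C=C(/C)Br
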